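## Retrosynthetic overview

- Vismiaphenone E is traced back through its tris-MOM ether to an aryl 1,1-dimethylpropargyl ether. The pyran ring is closed last, by propargyl Claisen rearrangement and oxa-6π closure onto C4a, the only unsubstituted ring carbon, with O1 on C8a.
- That ether comes from a 2,4,6-trihydroxy-3-prenylbenzophenone by etherification of the hydroxyl para to the ketone and MOM capping of the two ortho hydroxyls.
- The strategy rests on ring A (C4a, C5, C6, C7, C8, C8a): oxygen sits on C5, C7 and C8a, and the 4-hydroxybenzoyl group sits on C6 between two oxygenated carbons. This is the pattern left by a chain of three acetate units started on 4-hydroxybenzoate, so C6–C7 is cut.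
- The cut leads to a 6-(aroylmethyl)-4-hydroxy-3-prenyl-2-pyrone, which is opened and re-closed by base as a Claisen condensation. The pyrone comes from the dianion of 3-prenyl triacetic acid lactone and a MOM-protected methyl 4-hydroxybenzoate.
- Ring order: ring A (step 4), then the pyran ring (step 7). The target is achiral, so no stereocentre has to be set.

Key step: step 4

Remark: the hydroxyls on C5 and C7 are capped before the thermal ring closure, on the assumption that a free C5 hydroxyl would compete with the C8a oxygen in closing the ortho-quinone methide.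

## Route

Step 1
Reactants: 1 triacetic acid lactone (4-hydroxy-6-methyl-2H-pyran-2-one); 2 prenyl acetate (3-methylbut-2-en-1-yl acetate)
Product: 3 4-hydroxy-6-methyl-3-(3-methylbut-2-en-1-yl)-2H-pyran-2-one
Conditions: Pd(PPh3)4 (5 mol %), Et3N, toluene, 70 °C; 1 in slight excess
Reagents that add atoms: none
Why: Tsuji–Trost allylation: zerovalent palladium ionizes 2 to a π-prenyl complex, the soft pyrone enolate attacks through C3 at the unsubstituted terminus, and any O-prenyl ether is ionized again, so material should collect in the C3-prenyl pyrone.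

Step 2
Reactants: 4 methyl 4-hydroxybenzoate
Product: 5 methyl 4-(methoxymethoxy)benzoate
Conditions: NaH, MOMCl, THF–DMF, 0 °C to rt
Reagents that add atoms: chloromethyl methyl ether (MOMCl), COCCl
Why: Williamson-type O-alkylation of the sodium phenoxide with a reactive α-chloro ether; the resulting acetal tolerates the amide base, alkoxide and heat of the later steps.

Step 3
Reactants: 3 4-hydroxy-6-methyl-3-(3-methylbut-2-en-1-yl)-2H-pyran-2-one; 5 methyl 4-(methoxymethoxy)benzoate
Product: 7 4-hydroxy-6-[2-(4-(methoxymethoxy)phenyl)-2-oxoethyl]-3-(3-methylbut-2-en-1-yl)-2H-pyran-2-one, via dilithium pyrone dianion 6 (not isolated)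
Conditions: LiN(i-Pr)2 (3.3 equiv), THF–DMPU, −78 °C; then 5, −78 to 0 °C; then cold 1 M HCl to pH 3
Reagents that add atoms: none
Why: Claisen acylation of a pyrone dianion: after the hydroxyl, the vinylogous 6-methyl group is deprotonated, this more basic carbon attacks the non-enolizable ester, and the third equivalent of base takes up the acidic product so that it is not acylated twice.

Step 4
Reactants: 7 4-hydroxy-6-[2-(4-(methoxymethoxy)phenyl)-2-oxoethyl]-3-(3-methylbut-2-en-1-yl)-2H-pyran-2-one
Product: 9 [2,4,6-trihydroxy-3-(3-methylbut-2-en-1-yl)phenyl][4-(methoxymethoxy)phenyl]methanone, via open-chain triketo ester 8 (not isolated)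
Conditions: Mg(OMe)2 (excess), MeOH, reflux, argon; then 1 M HCl
Reagents that add atoms: none
Why: Magnesium-bound methoxide adds to the lactone carbonyl (future C7) and the ring opens to the magnesium chelate of triketo ester 8; the methylene between the two ketones (future C6), the most acidic carbon of the chain, then adds to the ester carbon and methoxide leaves, which forms C6–C7. The closest known reaction type is the base-induced rearrangement of 4-hydroxy-6-(2-oxoalkyl)-2-pyrones and of 3,5,7-triketo esters to acylphloroglucinols, a biomimetic Claisen (Dieckmann-type) cyclization. Ring A closes in the 6-exo-trig mode, and tautomerization of the cyclic trione to the phloroglucinol should lock the ring, so that the net change is an isomerization. No stereocentre is formed. The selectivity required is ester acylation (Claisen mode) over ketone addition (aldol mode): the only six-membered aldol closure would join the prenyl-bearing carbon to the aryl ketone and give a quaternary carbon that cannot aromatize and can revert, the 4-alkoxyphenyl ketone is a weak acceptor, and chelation of the diketonate by magnesium should hold the chain folded and shield it from retro-Claisen cleavage.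

Step 5
Reactants: 9 [2,4,6-trihydroxy-3-(3-methylbut-2-en-1-yl)phenyl][4-(methoxymethoxy)phenyl]methanone; 10 3-chloro-3-methylbut-1-yne
Product: 11 [2,6-dihydroxy-3-(3-methylbut-2-en-1-yl)-4-(2-methylbut-3-yn-2-yloxy)phenyl][4-(methoxymethoxy)phenyl]methanone
Conditions: DBU (1.2 equiv), CuCl2·2H2O (cat.), MeCN, 0 °C
Reagents that add atoms: none
Why: Copper-catalysed etherification of a phenol with a tertiary propargyl chloride (through a copper allenylidene-type electrophile) at a temperature too low for rearrangement; one equivalent of base ionizes the hydroxyl para to the ketone, the most acidic of the three, while the ortho hydroxyls are hydrogen-bonded to or crowded by the aroyl group and the 4'-oxygen is masked.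

Step 6
Reactants: 11 [2,6-dihydroxy-3-(3-methylbut-2-en-1-yl)-4-(2-methylbut-3-yn-2-yloxy)phenyl][4-(methoxymethoxy)phenyl]methanone
Product: 12 [2,6-bis(methoxymethoxy)-3-(3-methylbut-2-en-1-yl)-4-(2-methylbut-3-yn-2-yloxy)phenyl][4-(methoxymethoxy)phenyl]methanone
Conditions: NaH (2.5 equiv), MOMCl (3 equiv), THF–DMF, 0 °C to rt
Reagents that add atoms: chloromethyl methyl ether (MOMCl), COCCl
Why: Williamson-type acetalization of both sodium phenoxides; with the two hydroxyls ortho to the ketone capped, only the para oxygen can donate hydrogen and close the pyran ring in step 7.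

Step 7
Reactants: 12 [2,6-bis(methoxymethoxy)-3-(3-methylbut-2-en-1-yl)-4-(2-methylbut-3-yn-2-yloxy)phenyl][4-(methoxymethoxy)phenyl]methanone
Product: 14 [5,7-bis(methoxymethoxy)-2,2-dimethyl-8-(3-methylbut-2-en-1-yl)-2H-chromen-6-yl][4-(methoxymethoxy)phenyl]methanone, via ortho-allenyl phenol 13 (not isolated)
Conditions: o-xylene (degassed), 140 °C
Reagents that add atoms: none
Why: Aryl propargyl ether Claisen rearrangement to the only unsubstituted ortho carbon, enolization to allenyl phenol 13, 1,5-hydrogen shift from its sole free hydroxyl to the central allene carbon and oxa-6π electrocyclization of the ortho-quinone methide; rearrangement toward the prenyl-bearing carbon gives a dienone that cannot enolize and can return.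

Step 8
Reactants: 14 [5,7-bis(methoxymethoxy)-2,2-dimethyl-8-(3-methylbut-2-en-1-yl)-2H-chromen-6-yl][4-(methoxymethoxy)phenyl]methanone
Product: 15 vismiaphenone E, [5,7-dihydroxy-2,2-dimethyl-8-(3-methylbut-2-en-1-yl)-2H-chromen-6-yl](4-hydroxyphenyl)methanone
Conditions: 3 M aq. HCl, MeOH, 45 °C
Reagents that add atoms: none
Why: Acid-catalysed acetal exchange with methanol removes the three methoxymethyl groups; the two ortho to the ketone should leave first, and the C7 hydroxyl freed next to the prenyl group is held in a hydrogen bond to the ketone, which should slow acid-induced cyclization onto the prenyl double bond.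

## Compound list

1 | triacetic acid lactone (4-hydroxy-6-methyl-2H-pyran-2-one) | CC1=CC(O)=CC(=O)O1 | starting material
2 | prenyl acetate (3-methylbut-2-en-1-yl acetate) | CC(C)=CCOC(C)=O | starting material
3 | 4-hydroxy-6-methyl-3-(3-methylbut-2-en-1-yl)-2H-pyran-2-one | CC1=CC(O)=C(CC=C(C)C)C(=O)O1 | intermediate
4 | methyl 4-hydroxybenzoate | COC(=O)c1ccc(O)cc1 | starting material
5 | methyl 4-(methoxymethoxy)benzoate | COCOc1ccc(cc1)C(=O)OC | intermediate
6 | dilithium dianion of 3 (4-oxido, 6-lithiomethyl) | [Li+].[Li+].[CH2-]C1=CC([O-])=C(CC=C(C)C)C(=O)O1 | intermediate (not isolated)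
7 | 4-hydroxy-6-[2-(4-(methoxymethoxy)phenyl)-2-oxoethyl]-3-(3-methylbut-2-en-1-yl)-2H-pyran-2-one | CC(C)=CCC1=C(O)C=C(CC(=O)c2ccc(OCOC)cc2)OC1=O | intermediate
8 | methyl 7-[4-(methoxymethoxy)phenyl]-2-(3-methylbut-2-en-1-yl)-3,5,7-trioxoheptanoate (racemic at the enolizable C2; present as its magnesium enolate) | COC(=O)C(CC=C(C)C)C(=O)CC(=O)CC(=O)c1ccc(OCOC)cc1 | intermediate (not isolated)
9 | [2,4,6-trihydroxy-3-(3-methylbut-2-en-1-yl)phenyl][4-(methoxymethoxy)phenyl]methanone | CC(C)=CCc1c(O)cc(O)c(C(=O)c2ccc(OCOC)cc2)c1O | intermediate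
10 | 3-chloro-3-methylbut-1-yne | C#CC(C)(C)Cl | starting material
11 | [2,6-dihydroxy-3-(3-methylbut-2-en-1-yl)-4-(2-methylbut-3-yn-2-yloxy)phenyl][4-(methoxymethoxy)phenyl]methanone | CC(C)=CCc1c(OC(C)(C)C#C)cc(O)c(C(=O)c2ccc(OCOC)cc2)c1O | intermediate
12 | [2,6-bis(methoxymethoxy)-3-(3-methylbut-2-en-1-yl)-4-(2-methylbut-3-yn-2-yloxy)phenyl][4-(methoxymethoxy)phenyl]methanone | CC(C)=CCc1c(OC(C)(C)C#C)cc(OCOC)c(C(=O)c2ccc(OCOC)cc2)c1OCOC | intermediate
13 | [4-hydroxy-2,6-bis(methoxymethoxy)-3-(3-methylbuta-1,2-dien-1-yl)-5-(3-methylbut-2-en-1-yl)phenyl][4-(methoxymethoxy)phenyl]methanone | CC(C)=CCc1c(O)c(C=C=C(C)C)c(OCOC)c(C(=O)c2ccc(OCOC)cc2)c1OCOC | intermediate (not isolated)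
14 | [5,7-bis(methoxymethoxy)-2,2-dimethyl-8-(3-methylbut-2-en-1-yl)-2H-chromen-6-yl][4-(methoxymethoxy)phenyl]methanone | CC(C)=CCc1c(OCOC)c(C(=O)c2ccc(OCOC)cc2)c(OCOC)c2c1OC(C)(C)C=C2 | intermediate
15 | vismiaphenone E, [5,7-dihydroxy-2,2-dimethyl-8-(3-methylbut-2-en-1-yl)-2H-chromen-6-yl](4-hydroxyphenyl)methanone | CC(C)=CCc1c(O)c(C(=O)c2ccc(O)cc2)c(O)c2c1OC(C)(C)C=C2 | target

## Step count and risks

Total steps: 8. Longest linear sequence: 7 steps (steps 1, 3, 4, 5, 6, 7, 8, from triacetic acid lactone).

Steps most likely to fail: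

1. Step 4. The alkoxide may fail to open the lactone, whose carbonyl is flanked by the prenyl group and sits in a delocalized anion. The open chain may also lose its aroyl group by retro-Claisen cleavage, or close in a non-aromatizing aldol mode. The fallback takes the prenyl group out of the fold and sets out from 1 and 5. The dianion of 1 (LiN(i-Pr)2, THF, −78 °C) would be acylated with 5 to give 4-hydroxy-6-[2-(4-(methoxymethoxy)phenyl)-2-oxoethyl]-2H-pyran-2-one F1. Mg(OMe)2 in MeOH should rearrange this unsubstituted pyrone, the case nearest to the parent 6-phenacyl pyrone, to (2,4,6-trihydroxyphenyl)[4-(methoxymethoxy)phenyl]methanone F2. Mono C-prenylation of its phenoxide with prenyl bromide (aqueous KOH, 0 °C), an electrophilic alkylation at one of two equivalent free ring carbons, would then give 9, where the route is rejoined; steps 1 and 3 fall away.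

2. Step 5. The copper-activated tertiary electrophile may show poor site selectivity, with ether formation at a hydroxyl ortho to the ketone, double etherification, or C-alkylation at the free ring carbon. The fallback separates site selection from the tertiary etherification and sets out from 9. A hard, O-selective silyl chloride (i-Pr3SiCl, 1 equiv, imidazole, DMF, 0 °C) would mark the most acidic hydroxyl as [2,6-dihydroxy-3-(3-methylbut-2-en-1-yl)-4-(triisopropylsilyloxy)phenyl][4-(methoxymethoxy)phenyl]methanone F3. NaH and MOMCl would cap the two remaining hydroxyls to give [2,6-bis(methoxymethoxy)-3-(3-methylbut-2-en-1-yl)-4-(triisopropylsilyloxy)phenyl][4-(methoxymethoxy)phenyl]methanone F4. Bu4NF in THF would free the single phenol [4-hydroxy-2,6-bis(methoxymethoxy)-3-(3-methylbut-2-en-1-yl)phenyl][4-(methoxymethoxy)phenyl]methanone F5. This phenol can be etherified with an excess of 10 (DBU, CuCl2·2H2O, MeCN, 0 °C) without any competing hydroxyl, giving 12, where the route is rejoined; step 6 falls away.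

3. Step 8. While the slow 4'-MOM group is being removed, acid may drive cyclization of the prenyl group onto the freed C7 hydroxyl, addition to the prenyl double bond, or opening and isomerization of the chromene. The fallback moves the acid step to a point before these groups exist, finishes with base, and sets out from 11. Pivaloyl chloride (Et3N, DMAP, CH2Cl2) would cap the two ortho hydroxyls as [3-(3-methylbut-2-en-1-yl)-4-(2-methylbut-3-yn-2-yloxy)-2,6-bis(pivaloyloxy)phenyl][4-(methoxymethoxy)phenyl]methanone F6. Dilute HCl in MeOH at rt should then remove the 4'-MOM group, with no free hydroxyl next to the prenyl group and no chromene present, giving [3-(3-methylbut-2-en-1-yl)-4-(2-methylbut-3-yn-2-yloxy)-2,6-bis(pivaloyloxy)phenyl](4-hydroxyphenyl)methanone F7. Heating in o-xylene at 140 °C should close the pyran ring as in step 7 to give [2,2-dimethyl-8-(3-methylbut-2-en-1-yl)-5,7-bis(pivaloyloxy)-2H-chromen-6-yl](4-hydroxyphenyl)methanone F8. NaOMe in MeOH at rt would cleave the two aryl pivalates and deliver 15; steps 6 to 8 fall away.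

## Further compounds

F1 | step 4 | 4-hydroxy-6-[2-(4-(methoxymethoxy)phenyl)-2-oxoethyl]-2H-pyran-2-one | O=C1C=C(O)C=C(CC(=O)c2ccc(OCOC)cc2)O1
F2 | step 4 | (2,4,6-trihydroxyphenyl)[4-(methoxymethoxy)phenyl]methanone | Oc1cc(O)c(C(=O)c2ccc(OCOC)cc2)c(O)c1
F3 | step 5 | [2,6-dihydroxy-3-(3-methylbut-2-en-1-yl)-4-(triisopropylsilyloxy)phenyl][4-(methoxymethoxy)phenyl]methanone | CC(C)=CCc1c(O[Si](C(C)C)(C(C)C)C(C)C)cc(O)c(C(=O)c2ccc(OCOC)cc2)c1O
F4 | step 5 | [2,6-bis(methoxymethoxy)-3-(3-methylbut-2-en-1-yl)-4-(triisopropylsilyloxy)phenyl][4-(methoxymethoxy)phenyl]methanone | CC(C)=CCc1c(O[Si](C(C)C)(C(C)C)C(C)C)cc(OCOC)c(C(=O)c2ccc(OCOC)cc2)c1OCOC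
F5 | step 5 | [4-hydroxy-2,6-bis(methoxymethoxy)-3-(3-methylbut-2-en-1-yl)phenyl][4-(methoxymethoxy)phenyl]methanone | CC(C)=CCc1c(O)cc(OCOC)c(C(=O)c2ccc(OCOC)cc2)c1OCOC
F6 | step 8 | [3-(3-methylbut-2-en-1-yl)-4-(2-methylbut-3-yn-2-yloxy)-2,6-bis(pivaloyloxy)phenyl][4-(methoxymethoxy)phenyl]methanone | CC(C)=CCc1c(OC(C)(C)C#C)cc(OC(=O)C(C)(C)C)c(C(=O)c2ccc(OCOC)cc2)c1OC(=O)C(C)(C)C
F7 | step 8 | [3-(3-methylbut-2-en-1-yl)-4-(2-methylbut-3-yn-2-yloxy)-2,6-bis(pivaloyloxy)phenyl](4-hydroxyphenyl)methanone | CC(C)=CCc1c(OC(C)(C)C#C)cc(OC(=O)C(C)(C)C)c(C(=O)c2ccc(O)cc2)c1OC(=O)C(C)(C)C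
F8 | step 8 | [2,2-dimethyl-8-(3-methylbut-2-en-1-yl)-5,7-bis(pivaloyloxy)-2H-chromen-6-yl](4-hydroxyphenyl)methanone | CC(C)=CCc1c(OC(=O)C(C)(C)C)c(C(=O)c2ccc(O)cc2)c(OC(=O)C(C)(C)C)c2c1OC(C)(C)C=C2
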